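Time is what we want to remove from this problem. D and X react over the catalyst Z to give J, and the flasks differ in their charge of Z.

| flask | D | X | Z | remark |
|---|---|---|---|---|
| Thursday's | 0.020 M | 1.5 equiv | 0.13 mol% | run made earlier |
| Tuesday's | 0.020 M | 1.5 equiv | 0.3 mol% | run made earlier |
| flask | 0.020 M | 1.50 equiv | 0.2 mol% |  |

| run | time / min | J / % | D / % |
|---|---|---|---|
| Thursday's | 8.00 | 3 | 97 |
| Thursday's | 12.0 | 2 | 95 |
| Thursday's | 20.0 | 4 | 95 |
| Thursday's | 40.0 | 6 | 91 |
| Thursday's | 60.0 | 12 | 90 |
| Thursday's | 90.0 | 15 | 81 |
| Tuesday's | 15.0 | 9 | 94 |
| Tuesday's | 30.0 | 19 | 86 |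
| Tuesday's | 50.0 | 21 | 78 |
| Tuesday's | 60.0 | 29 | 73 |
| Tuesday's | 80.0 | 31 | 69 |
| Tuesday's | 90.0 | 32 | 65 |

(each reading ± 1.5 percentage points)

- no earlier run changes the charge of X; that part of a forecast is a guess

- factor on the rate of making J when 20% of the D are converted if X is charged twice over
- factor on the rate when 20% of the D are converted if Z is charged at 1 mol% instead

In Tuesday's run, the logarithm of charged over remaining D (J and D readings averaged) reads 0.180 after 30.0 min and 0.408 after 90.0 min, which is less than the 0.540 of a steady first-order decay. We read this as catalyst deactivation: a rate constant fading with a time constant of 95.2 min, the same at each loading, and starting in proportion to Z.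

Dividing the rate of that logarithm by the rate at which the active share of catalyst falls removes time. The logarithm then grows in step with the active share lost, up to a ceiling value in this fitted picture. We call that value the reach, 0.667 for Tuesday's run. Scaled by Z, it is 0.445 for the flask. At 20% conversion the logarithm is 0.223, so by our reckoning the flask keeps about half of its activity, 0.498, and a charge of 1 mol% keeps 0.900.

Which number must be good? A reach a tenth lower takes the flask's share to 0.443 and the other to 0.889, moving the factor to 10.0, so the flask's reach matters. Thursday's readings don't enter, and they serve as a check: the reach predicts 16.2% conversion after 90.0 min, against readings of 15% J and 81% D. Our factor for Z is 9.02. No run varies X, so for X we can only guess.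

The forecast says 1.5 for X and 5 for Z, noting “saturation is possible”, and its Z figure differs from ours. The flask gives 1.98 and 8.63.

    G → E (k = 380 h⁻¹)
    Z ⇌ L (K = 24.0, k = 1.30 h⁻¹)
    X + Z → Q (k = 9400 M⁻¹ h⁻¹)
    E ⇌ Z + J (K = 0.0370 M, k = 620 h⁻¹)
    D + Q → G (k = 1.10 × 10⁵ M⁻¹ h⁻¹)

The flask reaches 20% after 1.20 h. One over the kept share, 2.01, is the local order in Z that the reach implies, and the flask's apparent order is 1.9. Z passing into L and back, L being off-cycle, lifts that order from 1.0 in the same run without the step to 1.9. At 1 mol% the reach is 2.22, and the factor 8.63 stands above the loading ratio 5.00. Without the passing of Z into L, both ways, this flask's rate at 20% stands at 1.91 times the actual one.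

(The runs are calculated with constants of no real substance; the scatter is artificial.)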